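The numbers in the tables stem from a simulated flask for an exercise.

**Late readings.** Late in the earlier runs, at 50.0 min, amber stands at 10.0 % of its smaller charge and teal at 3.6 % of its larger one.

| flask | substrate | gas phase | protic impurity | remark | time |
|---|---|---|---|---|---|
| amber | 0.034 M | 13 mM (held) | 0.050 M | run made earlier |  |
| teal | 0.075 M | 13 mM (held) | 0.050 M | run made earlier |  |
| flask | 0.050 M | 13 mM (held) | 0.0500 M |  | 50 min |

| run | time / min | target / % |
|---|---|---|
| amber | 8.00 | 3.1 |
| amber | 15.0 | 5.5 |
| amber | 20.0 | 5.7 |
| amber | 30.0 | 7.3 |
| amber | 40.0 | 9.7 |
| amber | 50.0 | 10.0 |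
| teal | 8.00 | 2.0 |
| teal | 15.0 | 2.7 |
| teal | 20.0 | 3.6 |
| teal | 30.0 | 4.2 |
| teal | 40.0 | 4.0 |
| teal | 50.0 | 3.6 |

(standard deviation of a reading: 0.5 percentage points)

- amount of target at 50 min, in percent of the substrate charged
- concentration of dissolved gas in solution at 50 min, in percent of saturation

- at the start none of the gas phase is in solution

**Two extremes.** At constant selectivity, amber and teal would turn the same percentage into target, giving a yield ratio of 1. At a fixed [target], that ratio would equal teal's charge over amber's, 2.21. The readings give 2.78, more than the charge ratio, but a scatter of 0.5 percentage points on teal's small reading leaves this ratio loose. So this reading stands nearer the fixed-[target] extreme than the constant-selectivity one; within its scatter the runs may still lie between the two, and we reckon from the nearer extreme.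

**Late level.** Percentage times charge gives 3.40 mM for amber and 2.70 mM for teal. Their mean, 3.05 mM, is our late level, the [target] we expect at that time at these gas and impurity settings. Divided by the flask's charge of 0.050 M, it gives 6.10 %. The runs contain no reading of dissolved gas, so we give no number for it.

**The forecast.** The forecast says 6.2 % of target, a little above our figure, and 90 % of saturation: “Target formed therefore barely depends on substrate”.

**The result.** The flask gives 6.92 % of target and dissolved gas at 56.3 % of saturation.

    substrate + dissolved gas → target (k = 2.50 L mol⁻¹ min⁻¹)
    substrate → side product A (k = 0.0350 min⁻¹)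
    substrate + target → side product B (k = 3.60 L mol⁻¹ min⁻¹)
    dissolved gas + protic impurity → quenched reagent (k = 0.770 L mol⁻¹ min⁻¹)
    gas phase ⇌ dissolved gas, rate k5*(csat - [dissolved gas]) (kL = 0.0620 min⁻¹)

That is 3.46 mM of target against the late level of 3.05 mM. The neighbour flask with 0.20 M of substrate gives 1.42 % at the same time, where the late level reckons 1.52 %. In the flask at 11.8 min, the half-life of substrate by the step to target is 72 min, while by the step to side product A alone it is the shorter 20 min. By 50.0 min the flask holds 65.6 % of side product A.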